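**Assumption:** atoms carry the gibberellin/ent-kaurane numbers (C1–C20), and α/β refer to the faces as drawn in the usual gibberellin picture (C19 and C20 α; H5, H9, 18-CH3, 2-OH, 3-OH β), not inverted as in formal ent- nomenclature.

## Retrosynthetic overview

1. Target triacid 33 ⇐ trimethyl ester 32 ⇐ ring A enone 29 (diol from conjugate reduction/enolate hydroxylation, then ketone reduction) ⇐ Wolff contraction of the six-membered ring B in diazoketone 26.
2. 26 ⇐ ent-kaurane-type tetracycle 20, whose C5 and C4 are set by reductive methylation of dienone 18.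
3. Key step: oxidative dearomatisation of salicylate 16; the phenol para carbon (C10) is attacked by the ring C alkene and the cation is closed by an allylsilane, giving rings B and D, C8, C9, C10 and the exo-methylene at once.
4. 16 ⇐ aryl methyl ketone 14 (ring A, from dimethyl 3-hydroxyphthalate, which carries C19 and C6; CH2O supplies C20) + enol triflate 9 (ring C, C13 set by organocatalysis).
5. Ring order: C (built) and A (arene) → B and D together → ring A saturated and functionalised → ring B contracted.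

## Route

Step 1
Reactants: 1 methyl (E)-4-oxobut-2-enoate; 2 tert-butyl 3-oxobutanoate
Product: 5 methyl (1R)-5-oxocyclohex-3-ene-1-carboxylate, via Michael adduct 3 (not isolated), via cyclised tert-butyl ester 4 (not isolated)
Conditions: (S)-2-[diphenyl(trimethylsilyloxy)methyl]pyrrolidine (10 mol%), PhMe, 0 → 20 °C; then p-TsOH·H2O (0.3 equiv), PhMe, 80 °C
Reagents that add atoms: none
Why: Iminium-catalysed Michael addition sets C13 by attack on the enal face opposite the diphenyl(trimethylsilyloxy)methyl group of the (S)-pyrrolidine, and acid-mediated intramolecular aldol condensation with loss of isobutene and CO2 (organocatalytic cyclohexenone synthesis) leaves the 5-substituted cyclohex-2-enone.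

Step 2
Reactants: 5 methyl (1R)-5-oxocyclohex-3-ene-1-carboxylate
Product: 7 methyl (1R)-3-(trifluoromethylsulfonyloxy)cyclohex-3-ene-1-carboxylate, via lithium enolate 6 (not isolated)
Conditions: LiBH(s-Bu)3 (1.05 equiv), THF, −78 °C; then PhNTf2, −78 → 0 °C
Reagents that add atoms: N-phenylbis(trifluoromethanesulfonimide), O=S(=O)(N(c1ccccc1)S(=O)(=O)C(F)(F)F)C(F)(F)F
Why: Conjugate hydride reduction gives only the C8–C9 enolate, and its trapping as the enol triflate fixes the ring alkene on the side away from C13 (regiospecific enolate trapping); the ester is untouched at −78 °C.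

Step 3
Reactants: 7 methyl (1R)-3-(trifluoromethylsulfonyloxy)cyclohex-3-ene-1-carboxylate
Product: 9 (5R)-5-(3-trimethylsilylprop-1-en-2-yl)cyclohex-1-en-1-yl trifluoromethanesulfonate, via bis(silylmethyl) carbinol 8 (not isolated)
Conditions: Me3SiCH2MgCl (4 equiv), CeCl3 (4 equiv), THF, −78 → 0 °C; then SiO2, CH2Cl2, 20 °C
Reagents that add atoms: (trimethylsilyl)methylmagnesium chloride, C[Si](C)(C)C[Mg]Cl
Why: Double addition of the weakly basic Me3SiCH2MgCl/CeCl3 reagent to the ester followed by Peterson elimination (Bunnelle allylsilane synthesis) converts CO2Me into the 2-substituted allylsilane without touching the enol triflate or C13.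

Step 4
Reactants: 10 dimethyl 3-hydroxybenzene-1,2-dicarboxylate (dimethyl 3-hydroxyphthalate)
Product: 12 methyl 5-hydroxy-3-oxo-1,3-dihydro-2-benzofuran-4-carboxylate, via hydroxymethyl diester 11 (not isolated)
Conditions: (CH2O)n, conc. HCl, ZnCl2 (cat.), AcOH, 85 °C
Reagents that add atoms: formaldehyde (as paraformaldehyde), C=O
Why: Acid-mediated hydroxymethylation para to the phenol OH (Blanc/Lederer–Manasse type electrophilic substitution) is followed by lactonisation onto the neighbouring ester, so the phthalide carries C20 (CH2O), C6 (lactone C=O) and C19 (remaining ester).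

Step 5
Reactants: 12 methyl 5-hydroxy-3-oxo-1,3-dihydro-2-benzofuran-4-carboxylate
Product: 13 methyl 2-acetyl-6-hydroxy-3-(hydroxymethyl)benzoate
Conditions: MeLi (2.2 equiv), THF, −78 °C; aq NH4Cl
Reagents that add atoms: methyllithium, [Li]C
Why: Single nucleophilic addition of MeLi to the lactone gives a lithium lactolate that survives to work-up (lactone-to-ketone opening), while the phenoxide-deactivated, doubly ortho-substituted ester does not react.

Step 6
Reactants: 13 methyl 2-acetyl-6-hydroxy-3-(hydroxymethyl)benzoate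
Product: 14 methyl 2-acetyl-3-{[tert-butyl(dimethyl)silyl]oxymethyl}-6-hydroxybenzoate
Conditions: t-BuMe2SiCl (1.1 equiv), imidazole, DMF, 0 °C
Reagents that add atoms: tert-butyl(chloro)dimethylsilane, CC(C)(C)[Si](C)(C)Cl
Why: Selective silylation of the primary benzylic alcohol; the hydrogen-bonded salicylate OH is inert under these conditions.

Step 7
Reactants: 14 methyl 2-acetyl-3-{[tert-butyl(dimethyl)silyl]oxymethyl}-6-hydroxybenzoate; 9 (5R)-5-(3-trimethylsilylprop-1-en-2-yl)cyclohex-1-en-1-yl trifluoromethanesulfonate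
Product: 16 methyl 3-{[tert-butyl(dimethyl)silyl]oxymethyl}-6-hydroxy-2-{2-[(5R)-5-(3-trimethylsilylprop-1-en-2-yl)cyclohex-1-en-1-yl]acetyl}benzoate, via zinc enolate 15 (not isolated)
Conditions: LiN(SiMe3)2 (3.1 equiv), THF, −78 °C; ZnCl2 (2.2 equiv); then 9, Pd2(dba)3 (2.5 mol%), P(t-Bu)3 (6 mol%), 20 → 40 °C; AcOH, −78 °C
Reagents that add atoms: none
Why: Negishi-type palladium-catalysed α-alkenylation of the ketone zinc enolate with the enol triflate joins C7 to C8, and kinetic protonation leaves the β,γ-enone (C8=C9); the zinc enolate is too unreactive for Dieckmann closure onto the neighbouring, phenoxide-deactivated ester.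

Step 8
Reactants: 16 methyl 3-{[tert-butyl(dimethyl)silyl]oxymethyl}-6-hydroxy-2-{2-[(5R)-5-(3-trimethylsilylprop-1-en-2-yl)cyclohex-1-en-1-yl]acetyl}benzoate
Product: 18 methyl 20-[tert-butyl(dimethyl)silyl]oxy-3,6-dioxo-18-nor-ent-kaura-1,4,16-trien-19-oate, via aryloxyiodane 17 (not isolated)
Conditions: PhI(OCOCF3)2 (1.15 equiv), (CF3)2CHOH (0.005 M), −20 → 0 °C
Reagents that add atoms: none
Why: Proposed new method: ligand exchange at trivalent iodine gives an aryloxyiodane whose para carbon C10 (the ortho carbon C4 is blocked by CO2Me) is attacked by C9 of the ring C alkene through a chair-like six-membered transition state (H9 anti to C20) on the ring C face opposite the C13 side chain, and the resulting C8 cation is captured anti by the allylsilane, which can reach C8 only cis to the C13–C16 bond, so C13 fixes C8, C9 and C10 while rings B and D and the exo-methylene form together; the closest known reactions are phenol oxidative dearomatisation with allylsilane or alkene capture of the phenoxonium ion and allylsilane-terminated cation–olefin cyclisation.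

Step 9
Reactants: 18 methyl 20-[tert-butyl(dimethyl)silyl]oxy-3,6-dioxo-18-nor-ent-kaura-1,4,16-trien-19-oate
Product: 20 methyl 20-[tert-butyl(dimethyl)silyl]oxy-3,6-dioxo-ent-kaura-1,16-dien-19-oate, via lithium enolate 19 (not isolated)
Conditions: Li (2.1 equiv), NH3(l)/THF, −78 °C; t-BuOH (1.0 equiv); then MeI (6 equiv), −78 → −33 °C
Reagents that add atoms: iodomethane, CI
Why: Dissolving-metal reduction of the triply activated C4=C5 bond with in situ alkylation (Birch-type reductive methylation) protonates C5 anti to the axial C20 group (trans-decalin, also the thermodynamic epimer because C5 is α to the C6 ketone) and methylates the β-keto ester enolate at C4 from the face opposite C20, while the ring A enone survives because it is cross-conjugated with the enolate.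

Step 10
Reactants: 20 methyl 20-[tert-butyl(dimethyl)silyl]oxy-3,6-dioxo-ent-kaura-1,16-dien-19-oate
Product: 23 3,6-dioxo-ent-kaura-1,16-diene-19,20-dioic acid 19-methyl ester, via primary alcohol 21 (not isolated), via aldehyde 22 (not isolated)
Conditions: CrO3, H2SO4, H2O, acetone, 0 → 20 °C
Reagents that add atoms: water, O
Why: Jones oxidation: the acid cleaves the silyl ether and the primary alcohol is oxidised through the aldehyde hydrate to the C20 acid, while ketones, esters and the 1,1-disubstituted alkene are stable.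

Step 11
Reactants: 23 3,6-dioxo-ent-kaura-1,16-diene-19,20-dioic acid 19-methyl ester
Product: 24 dimethyl 3,6-dioxo-ent-kaura-1,16-diene-19,20-dioate
Conditions: Me3SiCHN2, MeOH/PhMe, 0 °C
Reagents that add atoms: (trimethylsilyl)diazomethane, C[Si](C)(C)C=[N+]=[N-]
Why: Methyl esterification with a diazoalkane masks the hindered C20 acid under neutral conditions before the diazo chemistry.

Step 12
Reactants: 24 dimethyl 3,6-dioxo-ent-kaura-1,16-diene-19,20-dioate
Product: 26 dimethyl 7-diazo-3,6-dioxo-ent-kaura-1,16-diene-19,20-dioate, via trifluoroacetyl ketone 25 (not isolated)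
Conditions: LiN(SiMe3)2 (1.1 equiv), THF, −78 °C; CF3CO2CH2CF3; then MeSO2N3, Et3N, H2O, MeCN, 20 °C
Reagents that add atoms: methanesulfonyl azide, CS(=O)(=O)N=[N+]=[N-]
Why: Detrifluoroacetylative diazo transfer (Danheiser variant of the Regitz reaction) occurs at C7, the only enolisable methylene (the ring A enone has no α-hydrogen and C8 is quaternary).

Step 13
Reactants: 26 dimethyl 7-diazo-3,6-dioxo-ent-kaura-1,16-diene-19,20-dioate
Product: 29 trimethyl 3-oxo-ent-gibberella-1,16-diene-7,19,20-trioate, via ketene 27 (not isolated), via C6 epimer 28 (not isolated)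
Conditions: hν (405 nm LED), MeOH, 20 °C; then KOt-Bu (0.2 equiv), t-BuOH/THF, 20 °C
Reagents that add atoms: methanol, CO
Why: Photochemical Wolff rearrangement: C5 migrates with retention to the carbene carbon and contracts ring B, methanol traps the ketene, and the hindered alkoxide, which is too poor a nucleophile to open the C3/C4 β-keto ester by retro-Claisen cleavage, equilibrates the kinetic C6 epimer through the only acidic C–H (H6) to the less hindered 6β-ester (trans to C4).

Step 14
Reactants: 29 trimethyl 3-oxo-ent-gibberella-1,16-diene-7,19,20-trioate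
Product: 31 trimethyl 2β-hydroxy-3-oxo-ent-gibberell-16-ene-7,19,20-trioate, via lithium enolate 30 (not isolated)
Conditions: LiBH(s-Bu)3 (1.05 equiv), THF, −78 °C; then 2-(phenylsulfonyl)-3-phenyloxaziridine, −78 → −40 °C
Reagents that add atoms: 2-(phenylsulfonyl)-3-phenyloxaziridine, O=S(=O)(N1OC1c1ccccc1)c1ccccc1
Why: Conjugate reduction gives the C2–C3 enolate regiospecifically, and Davis oxaziridine hydroxylation occurs on the β face of C2 because the axial α-CO2Me groups at C4 and C10 shield the α face.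

Step 15
Reactants: 31 trimethyl 2β-hydroxy-3-oxo-ent-gibberell-16-ene-7,19,20-trioate
Product: 32 trimethyl 2β,3β-dihydroxy-ent-gibberell-16-ene-7,19,20-trioate
Conditions: KBH(s-Bu)3 (2.2 equiv), THF, −78 °C
Reagents that add atoms: none
Why: The bulky trialkylborohydride attacks the C3 ketone equatorially and gives the axial 3β-alcohol cis to the 2β-OH (stereoselective hydride reduction); the methyl esters are inert at −78 °C.

Step 16
Reactants: 32 trimethyl 2β,3β-dihydroxy-ent-gibberell-16-ene-7,19,20-trioate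
Product: 33 2β,3β-dihydroxy-ent-gibberell-16-ene-7,19,20-trioic acid (the target gibberellin)
Conditions: LiS(n-Pr) (10 equiv), HMPA, 20 °C; then 1 M HCl
Reagents that add atoms: none
Why: SN2 demethylation by thiolate attacks the methyl carbons, so even the two hindered tertiary esters are cleaved, and acidification gives the triacid with the diol and alkene untouched.

## Compound list

1 | methyl (E)-4-oxobut-2-enoate | COC(=O)/C=C/C=O | starting material
2 | tert-butyl 3-oxobutanoate | CC(=O)CC(=O)OC(C)(C)C | starting material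
3 | tert-butyl (3R)-2-acetyl-3-(methoxycarbonyl)-5-oxopentanoate (Michael adduct, C2 epimers) | CC(=O)C(C(=O)OC(C)(C)C)[C@@H](CC=O)C(=O)OC | intermediate (not isolated)
4 | 1-tert-butyl 2-methyl (2R)-6-oxocyclohex-4-ene-1,2-dicarboxylate | COC(=O)[C@@H]1CC=CC(=O)C1C(=O)OC(C)(C)C | intermediate (not isolated)
5 | methyl (1R)-5-oxocyclohex-3-ene-1-carboxylate | COC(=O)[C@H]1CC(=O)C=CC1 | intermediate
6 | lithium enolate of 5 (C8–C9 enolate, 5R) | [Li+].[O-]C1=CCC[C@H](C1)C(=O)OC | intermediate (not isolated)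
7 | methyl (1R)-3-(trifluoromethylsulfonyloxy)cyclohex-3-ene-1-carboxylate | FC(F)(F)S(=O)(=O)OC1=CCC[C@H](C1)C(=O)OC | intermediate
8 | (5R)-5-[2-hydroxy-1,3-bis(trimethylsilyl)propan-2-yl]cyclohex-1-en-1-yl trifluoromethanesulfonate | FC(F)(F)S(=O)(=O)OC1=CCC[C@H](C1)C(O)(C[Si](C)(C)C)C[Si](C)(C)C | intermediate (not isolated)
9 | (5R)-5-(3-trimethylsilylprop-1-en-2-yl)cyclohex-1-en-1-yl trifluoromethanesulfonate | FC(F)(F)S(=O)(=O)OC1=CCC[C@H](C1)C(=C)C[Si](C)(C)C | intermediate
10 | dimethyl 3-hydroxybenzene-1,2-dicarboxylate | COC(=O)c1cccc(O)c1C(=O)OC | starting material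
11 | dimethyl 3-hydroxy-6-(hydroxymethyl)benzene-1,2-dicarboxylate | COC(=O)c1c(CO)ccc(O)c1C(=O)OC | intermediate (not isolated)
12 | methyl 5-hydroxy-3-oxo-1,3-dihydro-2-benzofuran-4-carboxylate | COC(=O)c1c(O)ccc2COC(=O)c12 | intermediate
13 | methyl 2-acetyl-6-hydroxy-3-(hydroxymethyl)benzoate (in equilibrium with its cyclic hemiketal) | COC(=O)c1c(O)ccc(CO)c1C(C)=O | intermediate
14 | methyl 2-acetyl-3-{[tert-butyl(dimethyl)silyl]oxymethyl}-6-hydroxybenzoate | COC(=O)c1c(O)ccc(CO[Si](C)(C)C(C)(C)C)c1C(C)=O | intermediate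
15 | chlorozinc enolate of 14 (lithium phenoxide) | COC(=O)c1c([O-])ccc(CO[Si](C)(C)C(C)(C)C)c1C(=C)O[Zn]Cl.[Li+] | intermediate (not isolated)
16 | methyl 3-{[tert-butyl(dimethyl)silyl]oxymethyl}-6-hydroxy-2-{2-[(5R)-5-(3-trimethylsilylprop-1-en-2-yl)cyclohex-1-en-1-yl]acetyl}benzoate | COC(=O)c1c(O)ccc(CO[Si](C)(C)C(C)(C)C)c1C(=O)CC1=CCC[C@H](C1)C(=C)C[Si](C)(C)C | intermediate
17 | aryloxy(phenyl)iodanyl trifluoroacetate of 16 | COC(=O)c1c(OI(c2ccccc2)OC(=O)C(F)(F)F)ccc(CO[Si](C)(C)C(C)(C)C)c1C(=O)CC1=CCC[C@H](C1)C(=C)C[Si](C)(C)C | intermediate (not isolated)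
18 | methyl 20-[tert-butyl(dimethyl)silyl]oxy-3,6-dioxo-18-nor-ent-kaura-1,4,16-trien-19-oate (9β-H; C20 α; C8 and C13 as in ent-kaurane) | C=C1C[C@]23C[C@H]1CC[C@H]2[C@]1(CO[Si](C)(C)C(C)(C)C)C=CC(=O)C(C(=O)OC)=C1C(=O)C3 | intermediate
19 | lithium C3–C4 enolate of the reduced β-keto ester (5β-H) | C=C1C[C@]23C[C@H]1CC[C@H]2[C@]1(CO[Si](C)(C)C(C)(C)C)C=CC([O-])=C(C(=O)OC)[C@H]1C(=O)C3.[Li+] | intermediate (not isolated)
20 | methyl 20-[tert-butyl(dimethyl)silyl]oxy-3,6-dioxo-ent-kaura-1,16-dien-19-oate (5β-H; 4β-CH3; 4α-CO2Me) | C=C1C[C@]23C[C@H]1CC[C@H]2[C@]1(CO[Si](C)(C)C(C)(C)C)C=CC(=O)[C@@](C)(C(=O)OC)[C@H]1C(=O)C3 | intermediate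
21 | methyl 20-hydroxy-3,6-dioxo-ent-kaura-1,16-dien-19-oate | C=C1C[C@]23C[C@H]1CC[C@H]2[C@]1(CO)C=CC(=O)[C@@](C)(C(=O)OC)[C@H]1C(=O)C3 | intermediate (not isolated)
22 | methyl 3,6,20-trioxo-ent-kaura-1,16-dien-19-oate | C=C1C[C@]23C[C@H]1CC[C@H]2[C@]1(C=O)C=CC(=O)[C@@](C)(C(=O)OC)[C@H]1C(=O)C3 | intermediate (not isolated)
23 | 3,6-dioxo-ent-kaura-1,16-diene-19,20-dioic acid 19-methyl ester | C=C1C[C@]23C[C@H]1CC[C@H]2[C@]1(C(=O)O)C=CC(=O)[C@@](C)(C(=O)OC)[C@H]1C(=O)C3 | intermediate
24 | dimethyl 3,6-dioxo-ent-kaura-1,16-diene-19,20-dioate | C=C1C[C@]23C[C@H]1CC[C@H]2[C@]1(C(=O)OC)C=CC(=O)[C@@](C)(C(=O)OC)[C@H]1C(=O)C3 | intermediate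
25 | dimethyl 3,6-dioxo-7-(trifluoroacetyl)-ent-kaura-1,16-diene-19,20-dioate | C=C1C[C@]23C[C@H]1CC[C@H]2[C@]1(C(=O)OC)C=CC(=O)[C@@](C)(C(=O)OC)[C@H]1C(=O)C3C(=O)C(F)(F)F | intermediate (not isolated)
26 | dimethyl 7-diazo-3,6-dioxo-ent-kaura-1,16-diene-19,20-dioate | C=C1C[C@]23C[C@H]1CC[C@H]2[C@]1(C(=O)OC)C=CC(=O)[C@@](C)(C(=O)OC)[C@H]1C(=O)C3=[N+]=[N-] | intermediate
27 | ring-contracted ketene (C6=C7=O on the five-membered ring B) | C=C1C[C@]23C[C@H]1CC[C@H]2[C@]1(C(=O)OC)C=CC(=O)[C@@](C)(C(=O)OC)[C@H]1C3=C=O | intermediate (not isolated)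
28 | 6-epimer of 29 (6α-CO2Me) | C=C1C[C@]23C[C@H]1CC[C@H]2[C@]1(C(=O)OC)C=CC(=O)[C@@](C)(C(=O)OC)[C@H]1[C@H]3C(=O)OC | intermediate (not isolated)
29 | trimethyl 3-oxo-ent-gibberella-1,16-diene-7,19,20-trioate (6β-CO2Me) | C=C1C[C@]23C[C@H]1CC[C@H]2[C@]1(C(=O)OC)C=CC(=O)[C@@](C)(C(=O)OC)[C@H]1[C@@H]3C(=O)OC | intermediate
30 | lithium C2–C3 enolate of the 1,2-dihydro derivative of 29 | C=C1C[C@]23C[C@H]1CC[C@H]2[C@]1(C(=O)OC)CC=C([O-])[C@@](C)(C(=O)OC)[C@H]1[C@@H]3C(=O)OC.[Li+] | intermediate (not isolated)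
31 | trimethyl 2β-hydroxy-3-oxo-ent-gibberell-16-ene-7,19,20-trioate | C=C1C[C@]23C[C@H]1CC[C@H]2[C@]1(C(=O)OC)C[C@H](O)C(=O)[C@@](C)(C(=O)OC)[C@H]1[C@@H]3C(=O)OC | intermediate
32 | trimethyl 2β,3β-dihydroxy-ent-gibberell-16-ene-7,19,20-trioate | C=C1C[C@]23C[C@H]1CC[C@H]2[C@]1(C(=O)OC)C[C@H](O)[C@H](O)[C@@](C)(C(=O)OC)[C@H]1[C@@H]3C(=O)OC | intermediate
33 | 2β,3β-dihydroxy-ent-gibberell-16-ene-7,19,20-trioic acid (the target gibberellin) | C=C1C[C@]23C[C@H]1CC[C@H]2[C@]1(C(=O)O)C[C@H](O)[C@H](O)[C@@](C)(C(=O)O)[C@H]1[C@@H]3C(=O)O | target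

## Step count and risks

Total: 16 steps. Longest linear sequence: 13 steps (steps 1–3 or steps 4–6, then steps 7–16).

The three steps most likely to fail:

- **Step 8 (key dearomatising bicyclisation).** The phenol is electron-poor, the C8 cation could lose a C7 proton instead of being captured, and the C9 facial selectivity rests on anti addition. The fallback separates oxidation from C–C bond formation. It sets out from 16, which is oxidised with PhI(OAc)2 in MeOH to the isolable para-quinol ether methyl 3-{[tert-butyl(dimethyl)silyl]oxymethyl}-3-methoxy-6-oxo-2-{2-[(5R)-5-(3-trimethylsilylprop-1-en-2-yl)cyclohex-1-en-1-yl]acetyl}cyclohexa-1,4-diene-1-carboxylate F1. F1 is then ionised without oxidant (BF3·OEt2 or Me3SiOSO2CF3, CH2Cl2, −78 °C) to the same C10 cation, which cyclises and is closed by the allylsilane. The fallback comes back to the route at 18.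

- **Step 7 (α-alkenylation of a hindered, ester-flanked ketone).** The fallback reverses the polarity of the coupling and sets out from 14 and 9. Compound 14 is enolised under soft conditions (Me3SiOSO2CF3, Et3N, CH2Cl2, 0 °C) to the bis-silylated enol ether methyl 3-{[tert-butyl(dimethyl)silyl]oxymethyl}-6-(trimethylsilyloxy)-2-[1-(trimethylsilyloxy)ethenyl]benzoate F2. NBS (THF, −78 → 0 °C, aqueous work-up, which also frees the phenol) converts F2 into the bromoketone methyl 2-(bromoacetyl)-3-{[tert-butyl(dimethyl)silyl]oxymethyl}-6-hydroxybenzoate F3. Compound 9 is borylated (B2pin2, PdCl2(dppf), KOAc, dioxane, 80 °C) to the alkenyl boronate 2-[(5R)-5-(3-trimethylsilylprop-1-en-2-yl)cyclohex-1-en-1-yl]-4,4,5,5-tetramethyl-1,3,2-dioxaborolane F4. Suzuki coupling of F3 with F4 (Pd(OAc)2, P(o-tol)3, K3PO4, THF/H2O) comes back to the route at 16 without ever forming a strongly basic enolate.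

- **Step 4 (electrophilic hydroxymethylation of a deactivated phenol).** The fallback replaces it by halogenation and cross-coupling and sets out from 10. Para-bromination (NBS, MeCN) gives dimethyl 3-bromo-6-hydroxybenzene-1,2-dicarboxylate F5. Palladium-catalysed hydroxymethylation of F5 with K[AcOCH2BF3] (Pd(OAc)2, RuPhos, Na2CO3, dioxane/H2O, 100 °C; the acetate is hydrolysed in the basic medium) gives 11, which lactonises with p-TsOH and comes back to the route at 12.

## Further compounds

F1 | step 8 | methyl 3-{[tert-butyl(dimethyl)silyl]oxymethyl}-3-methoxy-6-oxo-2-{2-[(5R)-5-(3-trimethylsilylprop-1-en-2-yl)cyclohex-1-en-1-yl]acetyl}cyclohexa-1,4-diene-1-carboxylate (C3 epimers) | COC(=O)C1=C(C(=O)CC2=CCC[C@H](C2)C(=C)C[Si](C)(C)C)C(CO[Si](C)(C)C(C)(C)C)(OC)C=CC1=O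
F2 | step 7 | methyl 3-{[tert-butyl(dimethyl)silyl]oxymethyl}-6-(trimethylsilyloxy)-2-[1-(trimethylsilyloxy)ethenyl]benzoate | COC(=O)c1c(O[Si](C)(C)C)ccc(CO[Si](C)(C)C(C)(C)C)c1C(=C)O[Si](C)(C)C
F3 | step 7 | methyl 2-(bromoacetyl)-3-{[tert-butyl(dimethyl)silyl]oxymethyl}-6-hydroxybenzoate | COC(=O)c1c(O)ccc(CO[Si](C)(C)C(C)(C)C)c1C(=O)CBr
F4 | step 7 | 2-[(5R)-5-(3-trimethylsilylprop-1-en-2-yl)cyclohex-1-en-1-yl]-4,4,5,5-tetramethyl-1,3,2-dioxaborolane | CC1(C)OB(OC1(C)C)C1=CCC[C@H](C1)C(=C)C[Si](C)(C)C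
F5 | step 4 | dimethyl 3-bromo-6-hydroxybenzene-1,2-dicarboxylate | COC(=O)c1c(Br)ccc(O)c1C(=O)OC
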